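**Plan**

- Rings: A carries the methoxy group, B is the meta-linked ring, C the phenol ring, D the para-linked ring. Cuts, in order: the ring C O–H (isopropyl ether); the bond from ring A to the ether oxygen of ring B, put back as a C(=O)–O ester with one CO inserted; the ester C–O bond; the benzylic C–C bond of the A–D ethano bridge; the C–D ether bond; the central C–C bond of the B–C ethano bridge.
- Forward: B–C stilbene by olefination, C–D ether by SNAr, A–D bridge by toluate aldol-lactonisation, one hydrogenation to the seco hydroxy acid, closure of the 19-membered lactone, CO extrusion to the 18-membered ring, deprotection.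
- Enabling feature: the ring A carbon that bears the oxygen to ring B lies between the methoxy-bearing carbon and the carbon carrying the ethano bridge to ring D. This di-ortho-substituted diaryl ether is an aryl 2-methoxy-6-alkylbenzoate less CO, and that benzoate is what lateral metalation of a 2-methoxy-6-methylbenzoate provides.
- Stereochemistry: the target is achiral; the E-alkene and the racemic lactone carbon made on the way are erased by the hydrogenation.

Key step: step 8

Remark: ring C is carried as its isopropyl ether, not a benzyl ether, because the hydrogenation of step 6 must free only the ring B phenol; the lactone and the contracted macrocycle are therefore isopropyl ethers.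

**Route**

Step 1
Reactants: 1 3,4-dihydroxybenzaldehyde
Product: 2 3-hydroxy-4-isopropoxybenzaldehyde
Conditions: 2-bromopropane, K2CO3 (1.0 equiv), DMF, 60 °C
Reagents that add atoms: 2-bromopropane, CC(C)Br
Why: Williamson etherification that should be selective for the 4-hydroxyl, because one equivalent of weak base ionises only the more acidic phenol para to the formyl group (regioselective monoalkylation of protocatechualdehyde).

Step 2
Reactants: 3 3-(benzyloxy)benzyl bromide
Product: 4 diethyl [3-(benzyloxy)benzyl]phosphonate
Conditions: P(OEt)3, neat, 140 °C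
Reagents that add atoms: triethyl phosphite, CCOP(OCC)OCC
Why: Michaelis–Arbuzov reaction of a primary benzylic bromide, driven by loss of bromoethane.

Step 3
Reactants: 2 3-hydroxy-4-isopropoxybenzaldehyde; 4 diethyl [3-(benzyloxy)benzyl]phosphonate
Product: 5 5-{(E)-2-[3-(benzyloxy)phenyl]ethenyl}-2-isopropoxyphenol
Conditions: KOtBu (3 equiv), DMF, 0 °C to rt; then aq. HCl
Reagents that add atoms: none
Why: Horner–Wadsworth–Emmons olefination of a benzylphosphonate anion, which should give the E-stilbene, with the extra base holding the phenol as a phenoxide that is meta to the formyl group and so leaves it electrophilic.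

Step 4
Reactants: 5 5-{(E)-2-[3-(benzyloxy)phenyl]ethenyl}-2-isopropoxyphenol; 6 4-fluorobenzaldehyde
Product: 7 4-(5-{(E)-2-[3-(benzyloxy)phenyl]ethenyl}-2-isopropoxyphenoxy)benzaldehyde
Conditions: K2CO3, DMF, 130 °C
Reagents that add atoms: none
Why: SNAr of the phenoxide on the aryl fluoride activated by the para formyl group, the standard diaryl ether construction of bis(bibenzyl) chemistry.

Step 5
Reactants: 8 ethyl 2-methoxy-6-methylbenzoate; 7 4-(5-{(E)-2-[3-(benzyloxy)phenyl]ethenyl}-2-isopropoxyphenoxy)benzaldehyde
Product: 11 rac-3-[4-(5-{(E)-2-[3-(benzyloxy)phenyl]ethenyl}-2-isopropoxyphenoxy)phenyl]-8-methoxy-3,4-dihydroisocoumarin, via lithiated toluate 9 (not isolated), via lithium aldolate 10 (not isolated)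
Conditions: LiN(iPr)2, THF, −78 °C; then 7, −78 °C to rt; then aq. HCl
Reagents that add atoms: none
Why: Lateral lithiation of the o-toluate (methyl acidified by the ortho ester) and aldol addition to the non-enolisable aldehyde, after which the alkoxide closes onto the ester to give the δ-lactone as a racemate whose single stereocentre is removed in step 6.

Step 6
Reactants: 11 rac-3-aryl-8-methoxy-3,4-dihydroisocoumarin
Product: 13 2-[2-(4-{5-[2-(3-hydroxyphenyl)ethyl]-2-isopropoxyphenoxy}phenyl)ethyl]-6-methoxybenzoic acid, via debenzylated bibenzyl lactone 12 (not isolated)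
Conditions: H2 (4 atm), Pd/C, EtOAc–AcOH, 50 °C
Reagents that add atoms: none
Why: Heterogeneous hydrogenation over palladium should saturate the stilbene, cleave the benzyl ether and hydrogenolyse the benzylic lactone C–O bond (a benzyl ester on a para-aryloxy ring, as in the classical conversion of 3-aryl-dihydroisocoumarins into 2-(2-arylethyl)benzoic acids), while the isopropyl, methyl and diaryl ethers are inert.

Step 7
Reactants: 13 2-[2-(4-{5-[2-(3-hydroxyphenyl)ethyl]-2-isopropoxyphenoxy}phenyl)ethyl]-6-methoxybenzoic acid
Product: 15 19-membered aryl ester macrolactone (ring A carbonyl to ring B oxygen; isopropyl ether on ring C), via acyl trifluoroacetate 14 (not isolated)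
Conditions: (CF3CO)2O (3 equiv), CH2Cl2, slow addition of 13 to 1 mM, rt
Reagents that add atoms: none
Why: Mixed-anhydride macrolactonisation in which the di-ortho-substituted acid ionises to an acylium ion that the phenol captures at oxygen (trifluoroacetic anhydride esterification of hindered aromatic acids with phenols), run at high dilution to favour the 19-membered ring over oligomers.

Step 8
Reactants: 15 19-membered aryl ester macrolactone
Product: 16 18-membered bis(bibenzyl) diaryl ether macrocycle, isopropyl ether of the target
Conditions: Ni(cod)2 (20 mol%), 3,4-bis(dicyclohexylphosphino)thiophene (40 mol%), K3PO4 (1.5 equiv), toluene (5 mM), 160 °C, sealed tube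
Reagents that add atoms: none
Why: Proposed new method: zerovalent nickel bearing the electron-rich diphosphine should add oxidatively to the C(acyl)–O bond of the aryl ester, possibly helped by chelation of the neighbouring ring A methoxy oxygen, to give an acyl divalent nickel phenoxide; CO then migrates to nickel and is lost at 160 °C, and C–O reductive elimination from the aryl divalent nickel phenoxide joins the former carbonyl-bearing carbon of ring A directly to the ring B oxygen. The closest known reaction type is the nickel-catalysed intermolecular decarbonylative conversion of aryl esters of aromatic (mostly azine) carboxylic acids into diaryl ethers, which has not been run as a ring contraction or on an electron-rich di-ortho-substituted benzoate. The 18-membered ring is not closed end to end but arises by contraction of the 19-membered lactone: aryl and phenoxide stay on one nickel centre and in one chain, so the bond forms inside a nickelacycle without the entropic cost of a macrocyclisation. No stereocentre is created. The step needs insertion into the acyl C–O bond only, not into the ring B aryl–O bond of the ester, the C–D diaryl ether or the methoxy and isopropoxy C–O bonds; on non-fused benzene rings the ester acyl bond is by far the most reactive of these, the hindered ester resists attack by K3PO4, and dilution should suppress phenoxide crossover to oligomers.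

Step 9
Reactants: 16 isopropyl ether of the target
Product: 18 CNP0309263.0 (target phenol), via aryloxydichloroborane 17 (not isolated)
Conditions: BCl3, CH2Cl2, −78 to 0 °C; then H2O
Reagents that add atoms: none
Why: Lewis-acid dealkylation in which BCl3 cleaves the secondary isopropyl aryl ether through an SN1-like pathway much faster than the methyl ether, a selectivity well established for isopropyl-protected phenols.

**Compound list**

1 | 3,4-dihydroxybenzaldehyde | O=Cc1ccc(O)c(O)c1 | starting material
2 | 3-hydroxy-4-isopropoxybenzaldehyde | O=Cc1ccc(OC(C)C)c(O)c1 | intermediate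
3 | 3-(benzyloxy)benzyl bromide | BrCc1cccc(OCc2ccccc2)c1 | starting material
4 | diethyl [3-(benzyloxy)benzyl]phosphonate | CCOP(=O)(Cc1cccc(OCc2ccccc2)c1)OCC | intermediate
5 | 5-{(E)-2-[3-(benzyloxy)phenyl]ethenyl}-2-isopropoxyphenol | CC(C)Oc1ccc(/C=C/c2cccc(OCc3ccccc3)c2)cc1O | intermediate
6 | 4-fluorobenzaldehyde | O=Cc1ccc(F)cc1 | starting material
7 | 4-(5-{(E)-2-[3-(benzyloxy)phenyl]ethenyl}-2-isopropoxyphenoxy)benzaldehyde | CC(C)Oc1ccc(/C=C/c2cccc(OCc3ccccc3)c2)cc1Oc1ccc(C=O)cc1 | intermediate
8 | ethyl 2-methoxy-6-methylbenzoate | CCOC(=O)c1c(C)cccc1OC | starting material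
9 | ethyl 2-(lithiomethyl)-6-methoxybenzoate (lithiated toluate) | CCOC(=O)c1c(C[Li])cccc1OC | intermediate
10 | lithium alkoxide of the aldol adduct of 9 and 7 (lithium aldolate, racemic) | CCOC(=O)c1c(CC(O[Li])c2ccc(Oc3cc(/C=C/c4cccc(OCc5ccccc5)c4)ccc3OC(C)C)cc2)cccc1OC | intermediate
11 | rac-3-[4-(5-{(E)-2-[3-(benzyloxy)phenyl]ethenyl}-2-isopropoxyphenoxy)phenyl]-8-methoxy-3,4-dihydroisocoumarin | COc1cccc2c1C(=O)OC(C2)c1ccc(Oc2cc(/C=C/c3cccc(OCc4ccccc4)c3)ccc2OC(C)C)cc1 | intermediate
12 | rac-3-(4-{5-[2-(3-hydroxyphenyl)ethyl]-2-isopropoxyphenoxy}phenyl)-8-methoxy-3,4-dihydroisocoumarin (debenzylated bibenzyl lactone) | COc1cccc2c1C(=O)OC(C2)c1ccc(Oc2cc(CCc3cccc(O)c3)ccc2OC(C)C)cc1 | intermediate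
13 | 2-[2-(4-{5-[2-(3-hydroxyphenyl)ethyl]-2-isopropoxyphenoxy}phenyl)ethyl]-6-methoxybenzoic acid (seco hydroxy acid) | COc1cccc(CCc2ccc(Oc3cc(CCc4cccc(O)c4)ccc3OC(C)C)cc2)c1C(=O)O | intermediate
14 | mixed anhydride of 13 with trifluoroacetic acid (acyl trifluoroacetate) | COc1cccc(CCc2ccc(Oc3cc(CCc4cccc(O)c4)ccc3OC(C)C)cc2)c1C(=O)OC(=O)C(F)(F)F | intermediate
15 | 19-membered aryl ester macrolactone, ring C isopropyl ether | COc1cccc2c1C(=O)Oc1cccc(c1)CCc1ccc(OC(C)C)c(c1)Oc1ccc(cc1)CC2 | intermediate
16 | 18-membered diaryl ether macrocycle, isopropyl ether of the target | COc1cccc2c1Oc1cccc(c1)CCc1ccc(OC(C)C)c(c1)Oc1ccc(cc1)CC2 | intermediate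
17 | aryloxydichloroborane of the target phenol | COc1cccc2c1Oc1cccc(c1)CCc1ccc(OB(Cl)Cl)c(c1)Oc1ccc(cc1)CC2 | intermediate
18 | CNP0309263.0 | COc1cccc2c1Oc1cccc(c1)CCc1ccc(O)c(c1)Oc1ccc(cc1)CC2 | target

**Step count and risks**

Total steps: 9. Longest linear sequence: 8 steps (1 → 2 → 5 → 7 → 11 → 13 → 15 → 16 → 18).

Steps most likely to fail:

1. Step 8 (proposed new method). Oxidative addition may not take place at the shielded, electron-rich acyl C–O bond. Retained CO may poison nickel before reductive elimination. Phenoxide exchange between nickel centres may give oligomeric ethers. Fallback by known chemistry, setting out from aldehyde 7 and returning at 16: the hindered bond from ring A to the ring B oxygen is made by SNAr and the ring is closed at the A–D bridge. The formyl group of 7 is masked with ethylene glycol and TsOH in toluene (Dean–Stark) as aryl dioxolane F1. Hydrogenation over Pd/C in EtOAc–THF at rt, with a little solid NaHCO3 to keep the medium free of acid, saturates the stilbene and removes the benzyl group to give phenol acetal F2. SNAr of F2 with 2-fluoro-3-methoxybenzaldehyde (K2CO3, DMF, 140 °C) attaches ring A through the hindered ether to give ring A aldehyde acetal F3. Aqueous HCl in THF releases dialdehyde F4. McMurry coupling with low-valent titanium from TiCl4 and Zn (pyridine, THF, reflux, high dilution) closes the 18-membered ring as macrocyclic stilbene F5. Hydrogenation (H2, Pd/C, EtOAc) of either alkene isomer gives 16, and step 9 follows.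

2. Step 7. Oligomerisation may outrun closure of the 19-membered ring. The acylium ion may attack ring D in an intramolecular Friedel–Crafts acylation to a seven-membered ketone. The phenol may be capped as its trifluoroacetate. The fallback sets out from 13 and returns at 15, and replaces the acid-promoted acylium pathway by a discrete acyl chloride closed under basic nucleophilic catalysis. Acid 13 is treated with oxalyl chloride and catalytic DMF in CH2Cl2 at 0 °C to give hydroxy acid chloride F6; the hindered acyl chloride should not react with the un-ionised phenol in the absence of base. F6 is added by syringe pump to DMAP and Et3N in toluene at 80 °C, so that the phenoxide attacks an N-acylpyridinium ion and no free acylium ion is present.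

3. Step 6. Alkene reduction and debenzylation should be fast, but hydrogenolysis of the lactone C–O bond may stall at lactone 12. The fallback sets out from 11 and returns at 13, and cleaves the C–O bond by elimination, not hydrogenolysis. KOtBu in DMSO at rt opens the dihydroisocoumarin by E1cB loss of the carboxylate to give, after acidification, bis-stilbene acid F7. Hydrogenation (H2, Pd/C, EtOAc–MeOH, rt) then saturates both alkenes and removes the benzyl group to give 13.

**Further compounds**

F1 | step 8 | 2-[4-(5-{(E)-2-[3-(benzyloxy)phenyl]ethenyl}-2-isopropoxyphenoxy)phenyl]-1,3-dioxolane | CC(C)Oc1ccc(/C=C/c2cccc(OCc3ccccc3)c2)cc1Oc1ccc(C2OCCO2)cc1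
F2 | step 8 | 3-(2-{3-[4-(1,3-dioxolan-2-yl)phenoxy]-4-isopropoxyphenyl}ethyl)phenol | CC(C)Oc1ccc(CCc2cccc(O)c2)cc1Oc1ccc(C2OCCO2)cc1
F3 | step 8 | 2-[3-(2-{3-[4-(1,3-dioxolan-2-yl)phenoxy]-4-isopropoxyphenyl}ethyl)phenoxy]-3-methoxybenzaldehyde | COc1cccc(C=O)c1Oc1cccc(CCc2ccc(OC(C)C)c(Oc3ccc(C4OCCO4)cc3)c2)c1
F4 | step 8 | 2-(3-{2-[3-(4-formylphenoxy)-4-isopropoxyphenyl]ethyl}phenoxy)-3-methoxybenzaldehyde | COc1cccc(C=O)c1Oc1cccc(CCc2ccc(OC(C)C)c(Oc3ccc(C=O)cc3)c2)c1
F5 | step 8 | 18-membered macrocycle with an A–D ethene bridge, ring C isopropyl ether (alkene isomer mixture) | COc1cccc2c1Oc1cccc(c1)CCc1ccc(OC(C)C)c(c1)Oc1ccc(cc1)C=C2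
F6 | step 7 | 2-[2-(4-{5-[2-(3-hydroxyphenyl)ethyl]-2-isopropoxyphenoxy}phenyl)ethyl]-6-methoxybenzoyl chloride | COc1cccc(CCc2ccc(Oc3cc(CCc4cccc(O)c4)ccc3OC(C)C)cc2)c1C(Cl)=O
F7 | step 6 | 2-{(E)-2-[4-(5-{(E)-2-[3-(benzyloxy)phenyl]ethenyl}-2-isopropoxyphenoxy)phenyl]ethenyl}-6-methoxybenzoic acid | COc1cccc(/C=C/c2ccc(Oc3cc(/C=C/c4cccc(OCc5ccccc5)c4)ccc3OC(C)C)cc2)c1C(=O)O
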